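Atom labels C1–C8 follow the target throughout: ring C1 (ketone), C2=C3, C4 (OMe), C5 (CH2), C6 (quaternary); side chain C8 (methine) and C7 (aryl ketone). Compound numbers 1–14 are those of the steps and the compound list.

## Analysis of the target

Target 14 is a cyclohex-2-en-1-one with a methoxy group on C4 and an all-carbon quaternary centre at C6. C6 carries an allyl group and a 1-(3,4-dimethoxyphenyl)-1-oxopropan-2-yl branch. The three stereocentres are (4S), (6S) and (8R). C4 and C6 are 1,3-related across C5, with the methoxy group cis to the C8 branch and trans to the allyl group. C8 is an acyclic centre bonded directly to the quaternary carbon. It is α to the aryl ketone and is the one centre that epimerises readily; C6 cannot epimerise, and C4 is at risk only through γ-deprotonation of the enone. The terminal alkene excludes free borane, hydrogenation and strong electrophiles. The γ-alkoxy enone tolerates neither strong base nor strong acid. Three carbonyl-level carbons (C1, C4, C7) must be told apart. The hard part is C6: it is flanked by the C1 carbonyl and the tertiary C8 and has no neighbouring handle for stereocontrol. The route rests on two features. First, C1(=O)–C2=C3–C4(O) is a cis-enedione reduced at one end, which is the oxidation level of a 2,5-disubstituted furan whose ring carbons become C1–C4 and whose methyl group becomes C5. Second, C6 is β to the C7 carbonyl, so the ring bond C5–C6 is a Michael bond between a C4 methyl ketone and a C6=C8 aroyl enone.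

## Retrosynthetic reasoning

**14 to 13 (O–CH3 bond at C4).** The methyl ether is cut last. A C4 hydroxyl is what a carbonyl reduction delivers, and a neutral, silver-mediated O-alkylation is the only operation the hydroxy enone 13 then has to survive. The forward step must methylate without enolising C8.

**13 to 12 (C4–H bond).** Removing the hydride leads to enedione 12. Of its three ketones only C4 has an unbranched neighbour (the C5 methylene). C1 sits beside the quaternary C6; C7 sits beside the branched C8 and is deactivated by the electron-rich aryl ring. A hydride donor of moderate reactivity should therefore choose C4. C4 is too far from C6 for dependable substrate control, because the two C6 substituents compete for the pseudoaxial position, so the face is assigned to a chiral catalyst. The reductant must not hydroborate the allyl group.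

**12 to 11 (C5–C6 bond, the key disconnection).** In 12, C5 is α to the C4 carbonyl and C6 is β to the C7 carbonyl, so this is the one ring bond that is a Michael bond. Cutting it gives 11, an acyclic triketone without any stereocentre. In 11, C5 is the methyl group of a methyl ketone and C6=C8 is a tetrasubstituted alkene bearing the C1 acyl and C7 aroyl groups. The gain is that one isomerisation forms the ring, the quaternary stereocentre and the complete C1/C4 oxidation pattern, with chirality supplied by a catalyst. Cutting C1–C6 would need acyl-anion or radical chemistry and would leave the enone to be made afterwards. Cutting C1–C2 would need an organometallic that the aryl ketone does not tolerate. The forward reaction has to make C5 nucleophilic while leaving the other acidic positions alone, reach C6 (possible only with a Z C2=C3), choose one face of C6, and protonate C8.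

**11 to 10 (C1=O, C4=O and the Z alkene from a furan).** The cis-enedione of 11 is retraced to the furan ring of 10 by oxidative ring opening. The ring guarantees the Z geometry, hides both ketones during the organometallic steps, and its methyl group is C5. The forward step must oxidise the heteroarene in the presence of the terminal alkene and release the enedione without Z-to-E isomerisation.

**10 to 8 and 9 (C7–aryl bond), 8 to 7.** The aryl ketone is made by acyl substitution of the N-methoxy-N-methylamide 8 with aryl Grignard reagent 9. The addition stops at the ketone stage, and the aryl ketone enters only after the alkene has been built. Amide 8 comes from ethyl ester 7.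

**7 to 5 and 6 (C6–furyl bond).** The tetrasubstituted alkene is completed by cross-coupling of enol triflate 5 with furyl boronate 6, which proceeds with retention of alkene geometry. This replaces a one-flask conjugate addition and α-methylation across a triple bond. That sequence would pass through an allenolate, which can lose the alkene geometry and is a poor partner for a methyl electrophile.

**5 to 4 (enol C–O bond).** Triflate 5 comes from β-keto ester 4. The chelated enolate places the sulfonyloxy group cis to the ester. After coupling, the furyl group (future C1) is cis to the ester (future C7), the arrangement wanted in 11. The alkene geometry is not transferred to 12, but a single isomer makes the key step a clean experiment.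

**4 to 1 and 2 (C6–C8 bond).** The future alkene carbons are joined by decarboxylative acylation of malonate half-ester 2 with acid 1, through imidazolide 3. C8 arrives with its methyl group and C6 with its allyl group already in place.

## Alternatives that were turned down

**Alternative 1:** The C4–O bond is cut first and the carbocycle is left for later. C1 is carried as a methyl ketal carbon whose methyl is the future C2, C7 as a benzylic alcohol tied into a lactol, and C6 bears two identical allyl groups (lactol A1). In the forward key step an electrophilic iodine source activates one of the two diastereotopic allyl groups and the hemiketal hydroxyl closes 5-exo onto C4. The product is the cis-fused 2,8-dioxabicyclo[3.3.0]octane A2, with the iodomethyl carbon C3 on C4 and one allyl group left on C6.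
- For it: the quaternary carbon is made by two identical alkylations with no stereochemical issue. C4 and C6 are then fixed together by a ring fusion that can only be cis, under control of C7 and C8. On the C4/C6 relationship this is more secure than a reagent-controlled reduction.
- Against it: A2 is far from 14. The six-membered ring still has to be closed between C2 and C3. That requires opening the ketal to a methyl ketone while an iodohydrin-type C3/C4 unit, which closes to an epoxide with base, is present. The C2=C3 unsaturation must be introduced afterwards, and the oxygens on C4 and C7 must be differentiated (one methylated, one oxidised).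
- Comparison: the chosen route forms the carbocycle, the quaternary centre and the enone oxidation pattern in one step and finishes two steps later. The price is dependence on catalyst control at C6 and C4.

**Alternative 2:** The C1–C2 bond is cut. C1 is a lactone carbonyl, C4 the alkoxy carbon of a chiral-pool γ-lactone, and C2=C3 a Z-iodoalkene attached to C4 (lactone A3). In the forward key step halogen–lithium exchange at C2 gives an alkenyllithium that attacks the lactone carbonyl. The bridged hemiketal alkoxide collapses to the cyclohexenone and frees the C4 alkoxide, which is methylated in the same flask. The product is A4, which has a tert-butyl ester where 14 has the aryl ketone.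
- For it: C4 is bought rather than made. C6 is set by alkylating a lactone enolate anti to the C4 substituent, which is well-understood substrate control and stronger than the catalyst control of the chosen key step. Ring, enone and methyl ether arise in one flask.
- Against it: the aryl ketone is missing. Turning a hindered tert-butyl ester beside a quaternary carbon into an electron-rich aryl ketone, with the enone and the enolisable C8 present, takes several steps at the most sensitive stage. The organolithium must spare the ester and C8–H. The attack passes through a strained oxabicyclo[2.2.1] geometry onto a neopentyl-type carbonyl. C8 has to be set during the lactone alkylations without an obvious control element, and the linear sequence is longer.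
- Comparison: the chosen route carries the aryl ketone from step 5 onward and uses an achiral precursor made in six steps.

**Alternative 3:** The C1–C6 bond is cut. C1 is an acyl radical precursor (phenyl selenoester A5) on a chain that already holds the C4 methoxy stereocentre, and C6=C8 is the same tetrasubstituted aroyl alkene. In the forward key step the acyl radical adds 6-exo to C6, and the resulting C8 radical, α to C7, takes hydrogen from a silane donor. The product is A6, the 2,3-dihydro target.
- For it: a nucleophilic acyl radical adds to an electron-poor alkene through an early transition state and tolerates a fully substituted terminus far better than a polar enamine addition. On the bond-forming event itself this alternative is the stronger one. The neutral conditions spare C8 and the allyl group, and C4 is set beforehand by standard asymmetric chemistry.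
- Against it: C6 is controlled only by 1,3-induction from the C4 methoxy group through a chair-like transition state, which is uncertain for two C6 substituents of similar size. C8 is set by hydrogen-atom transfer without control. A6 lacks C2=C3, so a late dehydrogenation of the C1 ketone is needed while the C7 ketone can enolise at C8. The chiral acyclic precursor is longer to make, and selenium and silane waste is produced.
- Comparison: the chosen route reaches the enone oxidation level directly from the furan and puts C6 under catalyst control. It accepts a less precedented bond formation in exchange.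

Key step: step 7

Remark on the chemistry: 2, 6 and 9 are taken as purchased reagents. The quinine-derived amine in step 7 and the (R)-oxazaborolidine in step 8 are assumed to give the (6S) and (4S) series on the models stated in those steps; the pseudoenantiomeric amine or the antipodal oxazaborolidine would be used if the sense is the opposite.

## Route

Step 1
Reactants: 1 but-3-enoic acid; 2 3-ethoxy-2-methyl-3-oxopropanoic acid (monoethyl methylmalonate)
Product: 4 ethyl 2-methyl-3-oxohex-5-enoate, via but-3-enoyl imidazolide 3 (not isolated)
Conditions: 1, 1,1'-carbonyldiimidazole, THF, 0 °C → rt; then 2, MgCl2, Et3N, MeCN, rt; aq. HCl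
Reagents that add atoms: none
Why: Masamune-type decarboxylative Claisen condensation: the magnesium enolate of the malonate half-ester is C-acylated by the imidazolide and loses CO2, giving the α-methyl β-keto ester (racemic at its labile C2) in one operation. The nearly neutral conditions are chosen so that the β,γ-alkene of the acyl donor should not move into conjugation.

Step 2
Reactants: 4 ethyl 2-methyl-3-oxohex-5-enoate
Product: 5 ethyl (2Z)-2-methyl-3-[(trifluoromethanesulfonyl)oxy]hexa-2,5-dienoate
Conditions: NaH, CH2Cl2, 0 °C; then Tf2O, −78 → 0 °C
Reagents that add atoms: trifluoromethanesulfonic anhydride, O=S(=O)(OS(=O)(=O)C(F)(F)F)C(F)(F)F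
Why: O-sulfonylation of the chelated sodium enolate of a β-keto ester; chelation holds the enolate oxygen cis to the ester carbonyl, so the Z enol triflate is expected. One equivalent of NaH removes only the doubly activated C2–H and leaves the allylic methylene alone.

Step 3
Reactants: 5 ethyl (2Z)-2-methyl-3-[(trifluoromethanesulfonyl)oxy]hexa-2,5-dienoate; 6 4,4,5,5-tetramethyl-2-(5-methylfuran-2-yl)-1,3,2-dioxaborolane
Product: 7 ethyl (2Z)-2-methyl-3-(5-methylfuran-2-yl)hexa-2,5-dienoate
Conditions: Pd(OAc)2 (5 mol %), 2-dicyclohexylphosphino-2',6'-dimethoxybiphenyl (10 mol %), K3PO4, THF/H2O, 40 °C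
Reagents that add atoms: none
Why: Suzuki–Miyaura coupling of an enol triflate; oxidative addition and reductive elimination at zerovalent and divalent palladium retain the alkene geometry, so the furyl group takes the place of the triflate cis to the ester. The phosphate base at 40 °C should leave the skipped diene unconjugated, and the excess boronate offsets protodeboronation.

Step 4
Reactants: 7 ethyl (2Z)-2-methyl-3-(5-methylfuran-2-yl)hexa-2,5-dienoate
Product: 8 (2Z)-N-methoxy-N,2-dimethyl-3-(5-methylfuran-2-yl)hexa-2,5-dienamide
Conditions: MeNH(OMe)·HCl, AlMe3, CH2Cl2, 0 → 40 °C; 1 M HCl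
Reagents that add atoms: N,O-dimethylhydroxylamine hydrochloride, CNOC.Cl
Why: Weinreb aminolysis of an ester with the aluminium amide formed in the flask; the reagent is nucleophilic but hardly basic, so the doubly allylic methylene and the alkene geometry should be left untouched even though the ester is hindered.

Step 5
Reactants: 8 (2Z)-N-methoxy-N,2-dimethyl-3-(5-methylfuran-2-yl)hexa-2,5-dienamide; 9 (3,4-dimethoxyphenyl)magnesium bromide
Product: 10 (2Z)-1-(3,4-dimethoxyphenyl)-2-methyl-3-(5-methylfuran-2-yl)hexa-2,5-dien-1-one
Conditions: 9 (1.5 equiv), THF, −20 → 0 °C; aq. NH4Cl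
Reagents that add atoms: none
Why: Weinreb ketone synthesis; the chelated tetrahedral adduct does not collapse before work-up, so the aryl ketone is formed without over-addition. Conjugate addition is blocked by the fully substituted β-carbon.

Step 6
Reactants: 10 (2Z)-1-(3,4-dimethoxyphenyl)-2-methyl-3-(5-methylfuran-2-yl)hexa-2,5-dien-1-one
Product: 11 (2Z,5Z)-1-(3,4-dimethoxyphenyl)-2-methyl-3-(prop-2-en-1-yl)octa-2,5-diene-1,4,7-trione
Conditions: N-bromosuccinimide (1.0 equiv), NaHCO3, acetone/H2O, −20 °C, dark; used without delay
Reagents that add atoms: water, O
Why: Oxidative ring opening of a 2,5-disubstituted furan: bromination at a furan α-carbon, addition of water at the other and loss of HBr from the 2,5-dihydrofuran release the cis-enedione. The furan is far more nucleophilic than the monosubstituted alkene, and the cold bicarbonate buffer is chosen so that the Z geometry set by the ring is kept.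

Step 7
Reactants: 11 (2Z,5Z)-1-(3,4-dimethoxyphenyl)-2-methyl-3-(prop-2-en-1-yl)octa-2,5-diene-1,4,7-trione
Product: 12 (5S)-5-[(2R)-1-(3,4-dimethoxyphenyl)-1-oxopropan-2-yl]-5-(prop-2-en-1-yl)cyclohex-2-ene-1,4-dione (ring position 5 is C6 of 14)
Conditions: 9-amino-9-deoxy-epi-quinine (20 mol %), salicylic acid (40 mol %), toluene (0.02 M), 25 °C
Reagents that add atoms: none
Why: Proposed new method: the primary amine condenses with C4, the only unhindered ketone of 11 (C1 and C7 are flanked by fully substituted carbons), and the iminium tautomerises to the 2-aminodiene, which is nucleophilic at C5. C5 then adds to C6, the β-carbon of the C7 aroyl enone, whose carbonyl is hydrogen-bonded to the protonated quinuclidine; the C7 enol is protonated at C8 and hydrolysis of the ring iminium returns the C4 ketone and the catalyst. The closest known reaction type is the cinchona-primary-amine-catalysed intramolecular Michael addition of ketone enamines (including 2-aminodienes from methyl enones) to enones; it has not been shown for a tetrasubstituted acceptor that ends as an all-carbon quaternary centre, hence the label. The ring closes 6-exo-trig, with C6=C8 exocyclic to the forming ring; attack at C8 would be a seven-membered closure, and only the Z C2=C3 geometry lets C5 reach C6. C6 is set by enantioface selection of the chiral amine alone, since 11 has no stereocentre; the donor is held on the C9 nitrogen and the acceptor on the quinuclidinium, and the quinine-derived amine is assumed to give (6S). C8 is set when the enol is protonated next to the new quaternary centre; this is the least secure selectivity, and the C8 epimers are to be separated by chromatography. The step needs C-attack at C6 to outrun three competitors: reversible aza-Michael addition and Z-to-E isomerisation at the very electrophilic C2=C3, and a reversible five-ring aldol of C5 onto C1. High dilution, a hindered amine, a weak acid co-catalyst and the irreversible gain of a C–C bond in a six-membered ring are relied on for that.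

Step 8
Reactants: 12 (5S)-5-[(2R)-1-(3,4-dimethoxyphenyl)-1-oxopropan-2-yl]-5-(prop-2-en-1-yl)cyclohex-2-ene-1,4-dione
Product: 13 (4S,6S)-6-[(2R)-1-(3,4-dimethoxyphenyl)-1-oxopropan-2-yl]-4-hydroxy-6-(prop-2-en-1-yl)cyclohex-2-en-1-one
Conditions: (R)-1-methyl-3,3-diphenyltetrahydro-1H,3H-pyrrolo[1,2-c][1,3,2]oxazaborole (20 mol %), catecholborane (1.3 equiv), toluene, −78 °C; MeOH, then aq. NaHCO3
Reagents that add atoms: none
Why: Corey–Bakshi–Shibata reduction with catecholborane, which does not hydroborate the allyl group at −78 °C. The C4 carbonyl is the only ketone with an unbranched neighbour and should react first; the (R)-catalyst is expected to give (4S) if the C3 alkene carbon acts as the larger substituent, as alkenyl groups do in enone reductions. The new centre at C4 is thus set by the catalyst and not by the remote C6.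

Step 9
Reactants: 13 (4S,6S)-6-[(2R)-1-(3,4-dimethoxyphenyl)-1-oxopropan-2-yl]-4-hydroxy-6-(prop-2-en-1-yl)cyclohex-2-en-1-one
Product: 14 (4S,6S)-6-[(2R)-1-(3,4-dimethoxyphenyl)-1-oxopropan-2-yl]-4-methoxy-6-(prop-2-en-1-yl)cyclohex-2-en-1-one
Conditions: Ag2O, MeI, 4 Å molecular sieves, CH2Cl2, rt, dark
Reagents that add atoms: iodomethane, CI
Why: Purdie methylation of an unhindered secondary allylic alcohol; silver oxide activates the iodide and takes up HI without forming an enolate, so C8 and the γ-oxygenated enone should be untouched.

## Compound list

1 | but-3-enoic acid | C=CCC(=O)O | starting material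
2 | 3-ethoxy-2-methyl-3-oxopropanoic acid (monoethyl methylmalonate) | CCOC(=O)C(C)C(=O)O | starting material
3 | 1-(1H-imidazol-1-yl)but-3-en-1-one (but-3-enoyl imidazolide) | C=CCC(=O)n1ccnc1 | intermediate (not isolated)
4 | ethyl 2-methyl-3-oxohex-5-enoate (racemic) | CCOC(=O)C(C)C(=O)CC=C | intermediate
5 | ethyl (2Z)-2-methyl-3-[(trifluoromethanesulfonyl)oxy]hexa-2,5-dienoate | CCOC(=O)/C(C)=C(\OS(=O)(=O)C(F)(F)F)CC=C | intermediate
6 | 4,4,5,5-tetramethyl-2-(5-methylfuran-2-yl)-1,3,2-dioxaborolane | Cc1ccc(o1)B1OC(C)(C)C(C)(C)O1 | starting material
7 | ethyl (2Z)-2-methyl-3-(5-methylfuran-2-yl)hexa-2,5-dienoate | CCOC(=O)/C(C)=C(\c1ccc(C)o1)CC=C | intermediate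
8 | (2Z)-N-methoxy-N,2-dimethyl-3-(5-methylfuran-2-yl)hexa-2,5-dienamide | CON(C)C(=O)/C(C)=C(\c1ccc(C)o1)CC=C | intermediate
9 | (3,4-dimethoxyphenyl)magnesium bromide | COc1ccc([Mg]Br)cc1OC | starting material
10 | (2Z)-1-(3,4-dimethoxyphenyl)-2-methyl-3-(5-methylfuran-2-yl)hexa-2,5-dien-1-one | COc1ccc(cc1OC)C(=O)/C(C)=C(\c1ccc(C)o1)CC=C | intermediate
11 | (2Z,5Z)-1-(3,4-dimethoxyphenyl)-2-methyl-3-(prop-2-en-1-yl)octa-2,5-diene-1,4,7-trione | CC(=O)/C=C\C(=O)/C(CC=C)=C(/C)C(=O)c1ccc(OC)c(OC)c1 | intermediate
12 | (5S)-5-[(2R)-1-(3,4-dimethoxyphenyl)-1-oxopropan-2-yl]-5-(prop-2-en-1-yl)cyclohex-2-ene-1,4-dione | C=CC[C@@]1([C@@H](C)C(=O)c2ccc(OC)c(OC)c2)CC(=O)C=CC1=O | intermediate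
13 | (4S,6S)-6-[(2R)-1-(3,4-dimethoxyphenyl)-1-oxopropan-2-yl]-4-hydroxy-6-(prop-2-en-1-yl)cyclohex-2-en-1-one | C=CC[C@@]1([C@@H](C)C(=O)c2ccc(OC)c(OC)c2)C[C@H](O)C=CC1=O | intermediate
14 | (4S,6S)-6-[(2R)-1-(3,4-dimethoxyphenyl)-1-oxopropan-2-yl]-4-methoxy-6-(prop-2-en-1-yl)cyclohex-2-en-1-one | C=CC[C@@]1([C@@H](C)C(=O)c2ccc(OC)c(OC)c2)C[C@H](OC)C=CC1=O | target

## Step count and least certain steps

Total step count: 9. Longest linear sequence: 9 steps (from 1 or 2 to 14); 6 and 9 enter as purchased reagents.

**Step 7 (key step).** Three things are most likely to go wrong.
- Ring closure may fail. The acceptor is fully substituted and twisted, so the aminodiene may instead be diverted into the reversible five-ring aldol onto C1, or the substrate may be drained by amine-induced Z-to-E isomerisation and aza-Michael addition at C2=C3.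
- Face discrimination at C6 may be insufficient, or the enantiomeric purity may erode through retro-Michael and re-addition.
- Protonation at C8 may be unselective.

Fallback, from 11 and rejoining at 13: 11 is converted with TBSOTf and i-Pr2NEt (CH2Cl2, −78 °C) into the silyl dienol ether (2Z,5Z)-7-[(tert-butyldimethylsilyl)oxy]-1-(3,4-dimethoxyphenyl)-2-methyl-3-(prop-2-en-1-yl)octa-2,5,7-triene-1,4-dione F1. An intramolecular Mukaiyama–Michael addition (TiCl4, CH2Cl2, −78 °C), which activates the acceptor and involves no amine, should close the same C5–C6 bond. After chromatographic removal of the C8 epimer this gives racemic 12 with the relative configuration of 12, F2. F2 is then reduced under the conditions of step 8. The catalyst should give both enantiomers the (4S) configuration, so the product is a pair of diastereomers: 13 and (4S,6R)-6-[(2S)-1-(3,4-dimethoxyphenyl)-1-oxopropan-2-yl]-4-hydroxy-6-(prop-2-en-1-yl)cyclohex-2-en-1-one F3. These are separated by chromatography, and the route continues from 13. This costs half of the material and does not improve the selectivity at C8.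

**Step 8.** The reduction may go to the wrong carbonyl, since aryl ketones such as C7 are standard substrates for this catalyst. The facial sense may also be wrong, through a mismatch with C6 or because the C5 side rather than the C3 alkene behaves as the larger group.

Fallback, from 12 and rejoining at 13: a Luche reduction (NaBH4, CeCl3·7H2O, MeOH, −78 °C), which selects the unhindered enone carbonyl on steric grounds, should give 13 together with its C4 epimer (4R,6S)-6-[(2R)-1-(3,4-dimethoxyphenyl)-1-oxopropan-2-yl]-4-hydroxy-6-(prop-2-en-1-yl)cyclohex-2-en-1-one F4. After separation, F4 is inverted by a Mitsunobu reaction (4-nitrobenzoic acid, PPh3, diisopropyl azodicarboxylate, THF, 0 °C) to (1S,5S)-5-[(2R)-1-(3,4-dimethoxyphenyl)-1-oxopropan-2-yl]-4-oxo-5-(prop-2-en-1-yl)cyclohex-2-en-1-yl 4-nitrobenzoate F5. Methanolysis of F5 (K2CO3, MeOH, 0 °C) gives 13.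

**Step 6.** The furan is deactivated by conjugation with the enone, so bromination of the allyl alkene may compete. The cis-enedione may isomerise to the trans isomer during reaction or isolation, and the triketone may decompose on silica.

Fallback, from 10 and rejoining at 11: dye-sensitised photooxygenation (O2, visible light, methylene blue, CH2Cl2, −78 °C) adds singlet oxygen across the furan in a [4+2] reaction and does not touch a monosubstituted alkene. It should give the endoperoxide (2Z)-1-(3,4-dimethoxyphenyl)-2-methyl-3-(4-methyl-2,3,7-trioxabicyclo[2.2.1]hept-5-en-1-yl)hexa-2,5-dien-1-one F6. F6 is reduced in the cold with dimethyl sulfide to 11 under neutral conditions.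

**Step 1.** The β,γ-double bond of the acyl donor may migrate into conjugation during activation and acylation, which would carry a propenyl group instead of an allyl group through the route.

Fallback, from 2 and rejoining at 7: 2 is acylated with 5-methylfuran-2-carbonyl chloride (MgCl2, Et3N, MeCN) to ethyl 2-methyl-3-(5-methylfuran-2-yl)-3-oxopropanoate F7. Non-chelating O-sulfonylation (TsCl, N-methylimidazole, Et3N) should give the E enol tosylate ethyl (2E)-2-methyl-3-(5-methylfuran-2-yl)-3-[(4-methylbenzenesulfonyl)oxy]prop-2-enoate F8. Suzuki–Miyaura coupling of F8 with 2-allyl-4,4,5,5-tetramethyl-1,3,2-dioxaborolane (Pd(OAc)2, 2-dicyclohexylphosphino-2',6'-dimethoxybiphenyl, K3PO4) gives 7. The allyl group then enters only after the β-keto ester stage.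

## Further compounds

F1 | step 7 | (2Z,5Z)-7-[(tert-butyldimethylsilyl)oxy]-1-(3,4-dimethoxyphenyl)-2-methyl-3-(prop-2-en-1-yl)octa-2,5,7-triene-1,4-dione | C=C(O[Si](C)(C)C(C)(C)C)/C=C\C(=O)/C(CC=C)=C(/C)C(=O)c1ccc(OC)c(OC)c1
F2 | step 7 | racemic 5-[1-(3,4-dimethoxyphenyl)-1-oxopropan-2-yl]-5-(prop-2-en-1-yl)cyclohex-2-ene-1,4-dione, relative configuration as in 12 | C=CCC1(C(C)C(=O)c2ccc(OC)c(OC)c2)CC(=O)C=CC1=O
F3 | step 7 | (4S,6R)-6-[(2S)-1-(3,4-dimethoxyphenyl)-1-oxopropan-2-yl]-4-hydroxy-6-(prop-2-en-1-yl)cyclohex-2-en-1-one | C=CC[C@]1([C@H](C)C(=O)c2ccc(OC)c(OC)c2)C[C@H](O)C=CC1=O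
F4 | step 8 | (4R,6S)-6-[(2R)-1-(3,4-dimethoxyphenyl)-1-oxopropan-2-yl]-4-hydroxy-6-(prop-2-en-1-yl)cyclohex-2-en-1-one | C=CC[C@@]1([C@@H](C)C(=O)c2ccc(OC)c(OC)c2)C[C@@H](O)C=CC1=O
F5 | step 8 | (1S,5S)-5-[(2R)-1-(3,4-dimethoxyphenyl)-1-oxopropan-2-yl]-4-oxo-5-(prop-2-en-1-yl)cyclohex-2-en-1-yl 4-nitrobenzoate | C=CC[C@@]1([C@@H](C)C(=O)c2ccc(OC)c(OC)c2)C[C@H](OC(=O)c2ccc(cc2)[N+](=O)[O-])C=CC1=O
F6 | step 6 | (2Z)-1-(3,4-dimethoxyphenyl)-2-methyl-3-(4-methyl-2,3,7-trioxabicyclo[2.2.1]hept-5-en-1-yl)hexa-2,5-dien-1-one (racemic) | CC12OOC(O1)(C=C2)/C(CC=C)=C(/C)C(=O)c1ccc(OC)c(OC)c1
F7 | step 1 | ethyl 2-methyl-3-(5-methylfuran-2-yl)-3-oxopropanoate | CCOC(=O)C(C)C(=O)c1ccc(C)o1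
F8 | step 1 | ethyl (2E)-2-methyl-3-(5-methylfuran-2-yl)-3-[(4-methylbenzenesulfonyl)oxy]prop-2-enoate | CCOC(=O)/C(C)=C(/OS(=O)(=O)c1ccc(C)cc1)c1ccc(C)o1
A1 | alternative 1 | 3,3-diallyl-5-(3,4-dimethoxyphenyl)-2,4-dimethyltetrahydrofuran-2-ol (lactol with two allyl groups on C6) | C=CCC1(CC=C)[C@@H](C)[C@H](c2ccc(OC)c(OC)c2)OC1(C)O
A2 | alternative 1 | cis-fused 2,8-dioxabicyclo[3.3.0]octane ketal with iodomethyl on C4 and one allyl group on C6 | C=CC[C@@]1([C@@H](C)[C@H](c3ccc(OC)c(OC)c3)O2)C[C@@H](CI)O[C@@]12C
A3 | alternative 2 | γ-lactone with a (Z)-2-iodovinyl group on C4 and, on C6, allyl and the tert-butyl propanoate branch | C=CC[C@@]1([C@@H](C)C(=O)OC(C)(C)C)C[C@@H](/C=C\I)OC1=O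
A4 | alternative 2 | tert-butyl (2R)-2-[(1S,5S)-5-methoxy-2-oxo-1-(prop-2-en-1-yl)cyclohex-3-en-1-yl]propanoate | C=CC[C@@]1([C@@H](C)C(=O)OC(C)(C)C)C[C@H](OC)C=CC1=O
A5 | alternative 3 | Se-phenyl selenoester of the acyclic C1–C8 chain with the C4 methoxy group and the C6=C8 aroyl alkene | C=CCC(C[C@H](OC)CCC(=O)[Se]c1ccccc1)=C(C)C(=O)c1ccc(OC)c(OC)c1
A6 | alternative 3 | (2S,4R)-2-[(2R)-1-(3,4-dimethoxyphenyl)-1-oxopropan-2-yl]-4-methoxy-2-(prop-2-en-1-yl)cyclohexan-1-one (2,3-dihydro target) | C=CC[C@@]1([C@@H](C)C(=O)c2ccc(OC)c(OC)c2)C[C@H](OC)CCC1=O
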